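**Retrosynthetic overview**
- Target ⇒ indole + a trans-(2R,3R) 2-indolyl glycidol: invertive opening at the indolylic epoxide carbon joins the two indole units and fixes the diarylmethine centre.
- Glycidol ⇒ (E)-3-(indol-2-yl)allyl alcohol: Ti/D-tartrate epoxidation (C–O bond formation) is the stereo-defining event for both centres.
- Allyl alcohol ⇒ 2-bromotryptophol acetate + (E)-Bu3SnCH=CHCH2OH (Stille coupling).
- 2-Bromotryptophol acetate ⇒ tryptophol acetate ⇒ tryptophol (NBS; Ac2O).
- Rings: both indole rings are bought intact; the only ring made is the transient oxirane, formed and opened in the last flask.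

Assumption: the target is the (2S,3S) isomer encoded by the SMILES (indol-3-yl anti to the C2 hydroxyl), and (E)-3-(tributylstannyl)prop-2-en-1-ol is bought as a catalogue reagent.

**Step 1**
Reactants: 1 tryptophol; 2 acetic anhydride
Product: 3 2-(1H-indol-3-yl)ethyl acetate (tryptophol acetate)
Conditions: Ac2O (1.2 equiv), pyridine, CH2Cl2, 0 °C to rt
Reagents that add atoms: acetic anhydride (2), CC(=O)OC(C)=O
Why: O-acetylation (nucleophilic acyl substitution) of the primary alcohol; without DMAP the weakly nucleophilic indole N–H is not acylated.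

**Step 2**
Reactants: 3 2-(1H-indol-3-yl)ethyl acetate; 4 N-bromosuccinimide
Product: 5 2-(2-bromo-1H-indol-3-yl)ethyl acetate
Conditions: NBS (1.0 equiv), CH2Cl2, 0 °C, dark; used at once
Reagents that add atoms: N-bromosuccinimide (4), O=C1CCC(=O)N1Br
Why: Electrophilic aromatic bromination of a 3-alkylindole ends at C2 because C3 is blocked, and the acetate prevents the bromocyclisation that free tryptophol would undergo.

**Step 3**
Reactants: 5 2-(2-bromo-1H-indol-3-yl)ethyl acetate; 6 (E)-3-(tributylstannyl)prop-2-en-1-ol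
Product: 7 2-{2-[(1E)-3-hydroxyprop-1-en-1-yl]-1H-indol-3-yl}ethyl acetate
Conditions: 6 (1.2 equiv), Pd2(dba)3 (2.5 mol%), AsPh3 (10 mol%), CuI (10 mol%), DMF, 50 °C
Reagents that add atoms: (E)-3-(tributylstannyl)prop-2-en-1-ol (6), CCCC[Sn](CCCC)(CCCC)/C=C/CO
Why: Stille cross-coupling of a heteroaryl bromide with an alkenylstannane proceeds with retention of the E geometry and tolerates the free N–H, the free O–H and the acetate.

**Step 4**
Reactants: 7 2-{2-[(1E)-3-hydroxyprop-1-en-1-yl]-1H-indol-3-yl}ethyl acetate; 8 tert-butyl hydroperoxide; 9 indole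
Product: 11 colletotryptin C, via epoxy alcohol 10 (not isolated)
Conditions: Ti(OiPr)4 (10 mol%), D-(−)-DIPT (12 mol%), TBHP (1.3 equiv, anhydrous), 4 Å MS, CH2Cl2, −25 °C; P(OMe)3 (0.3 equiv); then indole (3 equiv), Ti(OiPr)4 (1.2 equiv), −25 to 0 °C; Rochelle salt work-up
Reagents that add atoms: tert-butyl hydroperoxide (8), CC(C)(C)OO; indole (9), c1ccc2[nH]ccc2c1
Why: Proposed new method: a one-flask Sharpless asymmetric epoxidation / Ti(IV)-templated invertive Friedel–Crafts opening (a net enantioselective anti-hydroxy-indolylation of an allylic alcohol); the Ti–D-tartrate catalyst delivers oxygen to the face of 7 that gives the (2R,3R)-epoxide 10, whose C2–O bond is kept and becomes the (S)-carbinol; the Ti-bound epoxy alkoxide chelate then polarises the C3–O bond, which is benzylic to the electron-rich indol-2-yl group, and indole C3 attacks anti to the departing Ti-bound oxygen, so inversion gives the (S)-diarylmethine centre, while isopropoxide on Ti takes the Wheland proton so no free Brønsted acid builds up; the closest known reactions are the Ti(OiPr)4-mediated C3-selective opening of 2,3-epoxy alcohols by N, O and S nucleophiles and the Lewis-acid-promoted invertive opening of styrene oxides by indoles, neither shown in tandem with the epoxidation nor on an unprotected 2-indolyl glycidol.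

**Compound list**
1 | tryptophol, 2-(1H-indol-3-yl)ethanol | OCCc1c[nH]c2ccccc12 | starting material
2 | acetic anhydride | CC(=O)OC(C)=O | starting material
3 | 2-(1H-indol-3-yl)ethyl acetate | CC(=O)OCCc1c[nH]c2ccccc12 | intermediate
4 | N-bromosuccinimide | O=C1CCC(=O)N1Br | starting material
5 | 2-(2-bromo-1H-indol-3-yl)ethyl acetate | CC(=O)OCCc1c(Br)[nH]c2ccccc12 | intermediate
6 | (E)-3-(tributylstannyl)prop-2-en-1-ol | CCCC[Sn](CCCC)(CCCC)/C=C/CO | starting material
7 | 2-{2-[(1E)-3-hydroxyprop-1-en-1-yl]-1H-indol-3-yl}ethyl acetate | CC(=O)OCCc1c(/C=C/CO)[nH]c2ccccc12 | intermediate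
8 | tert-butyl hydroperoxide | CC(C)(C)OO | starting material
9 | indole | c1ccc2[nH]ccc2c1 | starting material
10 | 2-{2-[(2R,3R)-3-(hydroxymethyl)oxiran-2-yl]-1H-indol-3-yl}ethyl acetate (trans epoxy alcohol) | OC[C@H]1O[C@@H]1c2[nH]c3ccccc3c2CCOC(C)=O | intermediate
11 | colletotryptin C, 2-{2-[(1S,2S)-2,3-dihydroxy-1-(1H-indol-3-yl)propyl]-1H-indol-3-yl}ethyl acetate | CC(=O)OCCc1c([C@H](c2c[nH]c3ccccc23)[C@H](O)CO)[nH]c2ccccc12 | target

**Totals**
Total steps: 4. Longest linear sequence: 4 (tryptophol → 3 → 5 → 7 → 11).

**Three steps most likely to fail**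

Step 4 (proposed new step). Epoxide 10 may be consumed by isopropoxide or tartrate before indole attacks, or may open through a free cation with loss of stereospecificity. The fallback uses known chiral-pool Friedel–Crafts chemistry; it sets out from compound 3 (with indole 9) and comes back at compound 11. Indole 9 is converted with EtMgBr in THF into indolylmagnesium bromide and added at −78 °C to (R)-2,3-O-isopropylideneglyceraldehyde (O=C[C@H]1COC(C)(C)O1). This gives the carbinol (1H-indol-3-yl)[(4R)-2,2-dimethyl-1,3-dioxolan-4-yl]methanol F1 as a mixture of carbinol epimers, which does not matter because both ionise to the same cation. F1 and 3 (2 equiv) with catalytic diphenyl phosphate in CH2Cl2 at −20 °C give the 3-alkylideneindoleninium ion, which C2 of 3 attacks (the known C2-alkylation of 3-substituted indoles by 3-indolylmethanols). Attack anti to the dioxolane C–O bond (Felkin–Anh) is expected to give the acetonide 2-(2-{(S)-[(4S)-2,2-dimethyl-1,3-dioxolan-4-yl](1H-indol-3-yl)methyl}-1H-indol-3-yl)ethyl acetate F2; any minor diastereomer is removed by chromatography here. The carbinol centre comes from the chiral pool. Aqueous 80% AcOH at 40 °C removes the acetonide without touching the acetate and gives 11.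

Step 2. The N–H 2-bromoindole 5 is labile and may over-brominate or decompose before coupling. The fallback reverses the coupling polarity; it sets out from compound 3 and comes back at compound 7. Ir-catalysed C2–H borylation of 3 ([Ir(OMe)(cod)]2, dtbpy, B2pin2, THF, 60 °C) gives 2-[2-(4,4,5,5-tetramethyl-1,3,2-dioxaborolan-2-yl)-1H-indol-3-yl]ethyl acetate F3. A Pd(II)-catalysed oxidative boron-Heck reaction with acrolein (Pd(OAc)2, 2,9-dimethylphenanthroline, benzoquinone, MeCN, rt) gives the enal 2-{2-[(1E)-3-oxoprop-1-en-1-yl]-1H-indol-3-yl}ethyl acetate F4. Luche reduction (NaBH4, CeCl3·7H2O, MeOH, −20 °C) reduces only the aldehyde and gives 7.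

Step 3. Oxidative addition into the electron-rich N–H bromoindole may be slow, protodebromination may compete, and tin residues may carry into the titanium step. The fallback uses a boron partner with a protected side chain; it sets out from compound 5 and comes back at compound 7. Suzuki–Miyaura coupling of 5 with commercial (E)-tert-butyldimethyl{[3-(4,4,5,5-tetramethyl-1,3,2-dioxaborolan-2-yl)prop-2-en-1-yl]oxy}silane (Pd(dppf)Cl2, K3PO4, dioxane/H2O 10:1, 50 °C) gives the silyl ether 2-{2-[(1E)-3-(tert-butyldimethylsilyloxy)prop-1-en-1-yl]-1H-indol-3-yl}ethyl acetate F5. TBAF buffered with AcOH in THF at 0 °C removes the silyl group with the acetate intact and gives 7.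

**Further compounds**
F1 | step 4 | (1H-indol-3-yl)[(4R)-2,2-dimethyl-1,3-dioxolan-4-yl]methanol (carbinol epimers) | OC(c1c[nH]c2ccccc12)[C@H]3COC(C)(C)O3
F2 | step 4 | 2-(2-{(S)-[(4S)-2,2-dimethyl-1,3-dioxolan-4-yl](1H-indol-3-yl)methyl}-1H-indol-3-yl)ethyl acetate | CC(=O)OCCc1c([C@H](c2c[nH]c3ccccc23)[C@H]4COC(C)(C)O4)[nH]c5ccccc15
F3 | step 2 | 2-[2-(4,4,5,5-tetramethyl-1,3,2-dioxaborolan-2-yl)-1H-indol-3-yl]ethyl acetate | CC(=O)OCCc1c(B2OC(C)(C)C(C)(C)O2)[nH]c3ccccc13
F4 | step 2 | 2-{2-[(1E)-3-oxoprop-1-en-1-yl]-1H-indol-3-yl}ethyl acetate | CC(=O)OCCc1c(/C=C/C=O)[nH]c2ccccc12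
F5 | step 3 | 2-{2-[(1E)-3-(tert-butyldimethylsilyloxy)prop-1-en-1-yl]-1H-indol-3-yl}ethyl acetate | CC(=O)OCCc1c(/C=C/CO[Si](C)(C)C(C)(C)C)[nH]c2ccccc12
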